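**Outline**

- Cuts: the methyl ester goes back to a primary alcohol. The C5–CH3 bond of the 1,2-dioxolane is exchanged for a C5–O bond to the terminal oxygen of the C3 arm (a 2,6,7-trioxabicyclo[3.2.1]octane). Both peroxide C–O bonds then go back to H2O2 and a keto-oxetane, the ketone C–C bond to an N-methoxy-N-methylamide plus a side-chain alkyllithium, and the side chain to two bromides (copper coupling).
- What makes the key step possible: ring carbon C3, with its methyl group, its acetate arm and the C4 methylene that leads on to C5, corresponds atom for atom to (R)-mevalonolactone (carbinol carbon plus the other five carbons). The acetate arm and the C5 methyl share one face of the dioxolane, so the end oxygen of the arm can be clipped onto C5 as a ketal bridge (the oxane ring of the bicycle) and later swapped for methyl.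
- Forward: (a) four-membered ether from the ring-opened lactone; (b) side-chain iodide by copper coupling, then union of the halves as a ketone; (c) H2O2 builds the five-membered peroxide and acid adds the oxane bridge; (d) AlMe3 unclips the bridge while installing the C5 methyl; (e) oxidation and esterification.
- Stereochemistry: C3 is the carbinol carbon of (R)-mevalonolactone; its C–O bond survives the oxetane closure and is then exchanged for C–OO with one stereospecific inversion. The side-chain CH(CH3) comes unchanged from (S)-3-bromo-2-methylpropan-1-ol. C5 is made last, under control of C3 through the bicyclic ketal (retention at the ketal carbon).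

Key step: step 11

Remark on the chemistry: the hemiketal carbon of compound 15 is taken as an equilibrating mixture of epimers (in equilibrium with open-chain 14), which is of no consequence because step 10 converges both on one bicyclic ketal.

**Route**

Step 1
Reactants: 1 (R)-mevalonolactone
Product: 2 (3R)-3,5-dihydroxy-N-methoxy-N,3-dimethylpentanamide
Conditions: MeNH(OMe)·HCl, AlMe3, CH2Cl2, 0 °C → rt; aq potassium sodium tartrate
Reagents that add atoms: N,O-dimethylhydroxylamine hydrochloride, CNOC.Cl
Why: Weinreb aminolysis of a lactone by the aluminium amide formed in the flask opens the δ-lactone at the acyl carbon only, so the tertiary carbinol centre is not touched.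

Step 2
Reactants: 2 (3R)-3,5-dihydroxy-N-methoxy-N,3-dimethylpentanamide
Product: 3 (3R)-3-hydroxy-5-[methoxy(methyl)amino]-3-methyl-5-oxopentyl 4-methylbenzenesulfonate
Conditions: TsCl, Et3N, DMAP (cat.), CH2Cl2, 0 °C
Reagents that add atoms: 4-methylbenzenesulfonyl chloride, Cc1ccc(cc1)S(Cl)(=O)=O
Why: Chemoselective sulfonylation should take the primary hydroxyl and leave the hindered tertiary one, without involving the stereocentre.

Step 3
Reactants: 3 (3R)-3-hydroxy-5-[methoxy(methyl)amino]-3-methyl-5-oxopentyl 4-methylbenzenesulfonate
Product: 4 N-methoxy-N-methyl-2-[(2R)-2-methyloxetan-2-yl]acetamide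
Conditions: KOtBu, THF, 0 °C → rt
Reagents that add atoms: none
Why: Intramolecular Williamson etherification (4-exo-tet) of the tertiary alkoxide on the primary tosylate, helped by the fully substituted carbinol carbon, closes the oxetane without breaking the C–O bond of the stereocentre, so its configuration is retained.

Step 4
Reactants: 5 (S)-3-bromo-2-methylpropan-1-ol
Product: 6 (S)-(3-bromo-2-methylpropoxy)(tert-butyl)dimethylsilane
Conditions: TBSCl, imidazole, CH2Cl2, rt
Reagents that add atoms: tert-butyldimethylsilyl chloride, CC(C)(C)[Si](C)(C)Cl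
Why: Standard silyl ether formation masks the hydroxyl so that it cannot quench the Grignard reagent of the next step.

Step 5
Reactants: 6 (S)-(3-bromo-2-methylpropoxy)(tert-butyl)dimethylsilane; 7 (5-bromopentyl)benzene
Product: 9 tert-butyldimethyl{[(2R)-2-methyl-8-phenyloctyl]oxy}silane, via Grignard reagent 8 (not isolated)
Conditions: 7, Mg, THF, rt → 40 °C; then 6, Li2CuCl4 (cat.), NMP, THF, 0 °C → rt
Reagents that add atoms: none
Why: Copper-catalysed sp3–sp3 cross-coupling of a primary alkyl bromide with a primary alkyl Grignard reagent (Kochi coupling) joins the chain at a carbon next to, not at, the stereocentre, which therefore stays as bought (the descriptor changes by priority only).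

Step 6
Reactants: 9 tert-butyldimethyl{[(2R)-2-methyl-8-phenyloctyl]oxy}silane
Product: 10 (2R)-2-methyl-8-phenyloctan-1-ol
Conditions: TBAF, THF, rt
Reagents that add atoms: none
Why: Fluoride-mediated desilylation frees the primary alcohol and touches nothing else in this hydrocarbon chain.

Step 7
Reactants: 10 (2R)-2-methyl-8-phenyloctan-1-ol
Product: 11 [(7R)-8-iodo-7-methyloctyl]benzene
Conditions: I2, PPh3, imidazole, CH2Cl2, 0 °C → rt
Reagents that add atoms: iodine, II
Why: Appel-type iodination displaces the activated primary oxygen by SN2 at CH2, leaving the adjacent stereocentre alone.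

Step 8
Reactants: 11 [(7R)-8-iodo-7-methyloctyl]benzene; 4 N-methoxy-N-methyl-2-[(2R)-2-methyloxetan-2-yl]acetamide
Product: 13 (4R)-4-methyl-1-[(2R)-2-methyloxetan-2-yl]-10-phenyldecan-2-one, via alkyllithium 12 (not isolated)
Conditions: 11, t-BuLi (2 equiv), Et2O–pentane, −78 °C; then 4, −78 → −20 °C; aq NH4Cl
Reagents that add atoms: none
Why: Lithium–iodine exchange followed by Weinreb ketone synthesis should stop at the ketone because the chelated tetrahedral adduct persists until the quench, and an oxetane is inert to organolithiums when no Lewis acid is present.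

Step 9
Reactants: 13 (4R)-4-methyl-1-[(2R)-2-methyloxetan-2-yl]-10-phenyldecan-2-one
Product: 15 (5S)-5-(2-hydroxyethyl)-5-methyl-3-[(2R)-2-methyl-8-phenyloctyl]-1,2-dioxolan-3-ol (hemiketal epimers), via hydroperoxy ketone 14 (not isolated)
Conditions: ethereal H2O2 (anhydrous, excess), TMSOTf (0.2 equiv), Et2O, −78 → −20 °C
Reagents that add atoms: hydrogen peroxide, OO
Why: Lewis-acid-promoted perhydrolysis of a 2,2-disubstituted oxetane lets H2O2 attack the activated tertiary carbon opposite the departing oxygen (SN2-like, inversion at the future C3), and the β-hydroperoxy ketone so formed closes by itself to the five-membered peroxyhemiketal.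

Step 10
Reactants: 15 (5S)-5-(2-hydroxyethyl)-5-methyl-3-[(2R)-2-methyl-8-phenyloctyl]-1,2-dioxolan-3-ol
Product: 16 (1S,5S)-5-methyl-1-[(2R)-2-methyl-8-phenyloctyl]-2,6,7-trioxabicyclo[3.2.1]octane
Conditions: CSA (cat.), 4 Å molecular sieves, CH2Cl2, rt
Reagents that add atoms: none
Why: Acid-catalysed intramolecular peroxyketalization with loss of water closes the oxane bridge, and since the hydroxyethyl tether can reach the hemiketal carbon only from its own face, both hemiketal epimers should converge on one ketal whose configuration is fixed by the tertiary peroxide carbon.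

Step 11
Reactants: 16 (1S,5S)-5-methyl-1-[(2R)-2-methyl-8-phenyloctyl]-2,6,7-trioxabicyclo[3.2.1]octane
Product: 17 2-{(3S,5S)-3,5-dimethyl-5-[(2R)-2-methyl-8-phenyloctyl]-1,2-dioxolan-3-yl}ethan-1-ol
Conditions: AlMe3 (3 equiv, hexanes), CH2Cl2, −78 → 0 °C; aq potassium sodium tartrate
Reagents that add atoms: trimethylaluminium, C[Al](C)C
Why: Proposed new method: coordination of AlMe3 to O2 of the bicycle (the ether bridge, a better Lewis base than either peroxide oxygen) should weaken the C1–O2 bond until it heterolyses, leaving a peroxy-stabilized tertiary cation at C1 within the dioxolane and, still attached to C5 by the CH2CH2 arm, an R–O–AlMe3 aluminate; because this anion cannot leave the face it occupied, it passes one methyl group to C1 in a four-centre contact ion pair before the ions separate. Precedent is limited to two related reaction types: organoaluminium cleavage of bicyclic ketals and chiral acetals, which proceeds with retention, and Lewis-acid generation of peroxycarbenium ions from 3-alkoxy-1,2-dioxolanes followed by capture with carbon nucleophiles. No ring is formed; the six-membered oxane of the bicycle is opened while the 1,2-dioxolane is kept. The quaternary centre created (dioxolane C5) takes its configuration from C3: the bridge is necessarily cis to the C3 arm and methyl enters where oxygen left, so the C5 methyl becomes cis to the hydroxyethyl arm and the long chain trans to it. The selectivities required are cleavage of the ether C–O bond rather than a peroxide C–O or O–O bond and same-face delivery, and both rest on the bicyclic frame: aluminium prefers the more basic bridge oxygen, the di-tertiary peroxide is shielded, and the short tether reaches only one face of C1.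

Step 12
Reactants: 17 2-{(3S,5S)-3,5-dimethyl-5-[(2R)-2-methyl-8-phenyloctyl]-1,2-dioxolan-3-yl}ethan-1-ol
Product: 19 2-{(3R,5S)-3,5-dimethyl-5-[(2R)-2-methyl-8-phenyloctyl]-1,2-dioxolan-3-yl}acetic acid, via aldehyde 18 (not isolated)
Conditions: TEMPO (cat.), PhI(OAc)2, MeCN–H2O, rt
Reagents that add atoms: water, O
Why: Oxoammonium oxidation (TEMPO/PhI(OAc)2) carries the primary alcohol through the aldehyde hydrate to the acid under mildly acidic conditions that should leave the di-tertiary dialkyl peroxide and the phenyl ring alone (the descriptor at C3 changes by priority only).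

Step 13
Reactants: 19 2-{(3R,5S)-3,5-dimethyl-5-[(2R)-2-methyl-8-phenyloctyl]-1,2-dioxolan-3-yl}acetic acid
Product: 20 methyl 2-{(3R,5S)-3,5-dimethyl-5-[(2R)-2-methyl-8-phenyloctyl]-1,2-dioxolan-3-yl}acetate
Conditions: TMSCHN2, PhMe–MeOH, 0 °C
Reagents that add atoms: (trimethylsilyl)diazomethane, C[Si](C)(C)C=[N+]=[N-]
Why: Base-free O-methylation of the carboxylic acid by a diazoalkane avoids the β-elimination to which a β-peroxy ester is prone under basic conditions.

**Compound list**

1 | (R)-mevalonolactone, (4R)-4-hydroxy-4-methyloxan-2-one | C[C@@]1(O)CCOC(=O)C1 | starting material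
2 | (3R)-3,5-dihydroxy-N-methoxy-N,3-dimethylpentanamide | CON(C)C(=O)C[C@](C)(O)CCO | intermediate
3 | (3R)-3-hydroxy-5-[methoxy(methyl)amino]-3-methyl-5-oxopentyl 4-methylbenzenesulfonate | CON(C)C(=O)C[C@](C)(O)CCOS(=O)(=O)c1ccc(C)cc1 | intermediate
4 | N-methoxy-N-methyl-2-[(2R)-2-methyloxetan-2-yl]acetamide | CON(C)C(=O)C[C@@]1(C)CCO1 | intermediate
5 | (S)-3-bromo-2-methylpropan-1-ol | OC[C@H](C)CBr | starting material
6 | (S)-(3-bromo-2-methylpropoxy)(tert-butyl)dimethylsilane | CC(C)(C)[Si](C)(C)OC[C@H](C)CBr | intermediate
7 | (5-bromopentyl)benzene | BrCCCCCc1ccccc1 | starting material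
8 | (5-phenylpentyl)magnesium bromide | Br[Mg]CCCCCc1ccccc1 | intermediate (not isolated)
9 | tert-butyldimethyl{[(2R)-2-methyl-8-phenyloctyl]oxy}silane | CC(C)(C)[Si](C)(C)OC[C@H](C)CCCCCCc1ccccc1 | intermediate
10 | (2R)-2-methyl-8-phenyloctan-1-ol | OC[C@H](C)CCCCCCc1ccccc1 | intermediate
11 | [(7R)-8-iodo-7-methyloctyl]benzene | IC[C@H](C)CCCCCCc1ccccc1 | intermediate
12 | (2-methyl-8-phenyloctyl)lithium, spatial arrangement of 11 unchanged (formally 2S because lithium ranks below carbon) | [Li]C[C@H](C)CCCCCCc1ccccc1 | intermediate (not isolated)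
13 | (4R)-4-methyl-1-[(2R)-2-methyloxetan-2-yl]-10-phenyldecan-2-one | C[C@]1(CC(=O)C[C@H](C)CCCCCCc2ccccc2)CCO1 | intermediate
14 | (3S,7R)-3-hydroperoxy-1-hydroxy-3,7-dimethyl-13-phenyltridecan-5-one | OCC[C@](C)(OO)CC(=O)C[C@H](C)CCCCCCc1ccccc1 | intermediate (not isolated)
15 | (5S)-5-(2-hydroxyethyl)-5-methyl-3-[(2R)-2-methyl-8-phenyloctyl]-1,2-dioxolan-3-ol, both C3 epimers | OCC[C@@]1(C)CC(O)(C[C@H](C)CCCCCCc2ccccc2)OO1 | intermediate
16 | (1S,5S)-5-methyl-1-[(2R)-2-methyl-8-phenyloctyl]-2,6,7-trioxabicyclo[3.2.1]octane | C[C@]12CCO[C@](C[C@H](C)CCCCCCc3ccccc3)(C1)OO2 | intermediate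
17 | 2-{(3S,5S)-3,5-dimethyl-5-[(2R)-2-methyl-8-phenyloctyl]-1,2-dioxolan-3-yl}ethan-1-ol | OCC[C@@]1(C)C[C@](C)(C[C@H](C)CCCCCCc2ccccc2)OO1 | intermediate
18 | 2-{(3R,5S)-3,5-dimethyl-5-[(2R)-2-methyl-8-phenyloctyl]-1,2-dioxolan-3-yl}acetaldehyde | O=CC[C@@]1(C)C[C@](C)(C[C@H](C)CCCCCCc2ccccc2)OO1 | intermediate (not isolated)
19 | 2-{(3R,5S)-3,5-dimethyl-5-[(2R)-2-methyl-8-phenyloctyl]-1,2-dioxolan-3-yl}acetic acid | OC(=O)C[C@@]1(C)C[C@](C)(C[C@H](C)CCCCCCc2ccccc2)OO1 | intermediate
20 | methyl 2-{(3R,5S)-3,5-dimethyl-5-[(2R)-2-methyl-8-phenyloctyl]-1,2-dioxolan-3-yl}acetate | COC(=O)C[C@@]1(C)C[C@](C)(C[C@H](C)CCCCCCc2ccccc2)OO1 | target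

**Step count and risks**

Total step count: 13. Longest linear sequence: 10 steps (steps 4 to 13, from compound 5).

Steps most likely to fail:

1. Step 11 (proposed new method). The aluminium reagent may attack the O–O bond instead of the ketal. Ionization may also run towards the oxane oxocarbenium ion with loss of the peroxide, or methyl may be delivered from outside the ion pair so that facial control is lost. The fallback uses a known electrophile-induced peroxide cyclization and sets out from ketone 13. Wittig methylenation (Ph3P=CH2 from Ph3PCH3Br and NaN(SiMe3)2, THF, −78 → 0 °C) should give (S)-2-methyl-2-[(R)-4-methyl-2-methylidene-10-phenyldecyl]oxetane F1 (spatial arrangement of 13 unchanged). Perhydrolysis as in step 9 (ethereal H2O2, TMSOTf, Et2O, −78 °C) should open the oxetane with inversion to (3R,7R)-3-hydroperoxy-3,7-dimethyl-5-methylidene-13-phenyltridecan-1-ol F2. Cycloperoxymercuration (Hg(OAc)2, CH2Cl2, rt), a 5-exo attack of the hydroperoxide on the more substituted alkene carbon, should close the 1,2-dioxolane to acetoxy{[(5S)-5-(2-hydroxyethyl)-5-methyl-3-[(2R)-2-methyl-8-phenyloctyl]-1,2-dioxolan-3-yl]methyl}mercury F3, expected as a pair of epimers at the new ring carbon. Alkaline NaBH4 (0 °C) then replaces mercury by hydrogen, turning the CH2Hg group into the C5 methyl. The sequence comes back to the route at alcohol 17, which would have to be separated from its C5 epimer because this closure has no bicyclic relay.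

2. Step 9. With the ketone present, the activated oxetane may ionize fully at the tertiary carbon (erosion of the inversion), lose a proton to give an enone, or the ketone may be drawn into perhydrate and oligomeric peroxide formation. The fallback installs the peroxide before the ketone exists and sets out from oxetane amide 4 (with alkyllithium 12 made from 11 as in step 8). Ethereal H2O2 and TMSOTf (Et2O, −78 °C) should give (S)-3-hydroperoxy-5-hydroxy-N-methoxy-N,3-dimethylpentanamide F4. 2,2-Dimethoxypropane with PPTS (CH2Cl2, rt) ties the hydroperoxide and the alcohol together as N-methoxy-N-methyl-2-[(S)-3,3,7-trimethyl-1,2,4-trioxepan-7-yl]acetamide F5. Acylation of 12 by this amide at −78 °C, where the hindered di-tertiary peroxyketal should outlast the organolithium, gives (R)-4-methyl-10-phenyl-1-[(S)-3,3,7-trimethyl-1,2,4-trioxepan-7-yl]decan-2-one F6. TsOH (cat.) in CH2Cl2 then exchanges the acetone ketal for the internal ketone with loss of acetone, and the sequence comes back to the route at bicyclic peroxyketal 16.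

3. Step 8. The alkyllithium may deprotonate the amide at the α-carbon, after which β-elimination would open the strained oxetane, or the adduct may collapse early and add a second time. The fallback forms the C–C bond at the aldehyde oxidation level with a non-basic organometallic and sets out from amide 4. i-Bu2AlH (THF, −78 °C) should give 2-[(2R)-2-methyloxetan-2-yl]acetaldehyde F7. The organocerium reagent made from 12 and CeCl3 (THF, −78 °C) adds to it to give (4R)-4-methyl-1-[(2R)-2-methyloxetan-2-yl]-10-phenyldecan-2-ol F8 as both carbinol epimers, which is of no consequence. Dess–Martin periodinane buffered with NaHCO3 (CH2Cl2, rt) oxidizes the carbinol under neutral conditions, and the sequence comes back to the route at ketone 13.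

**Further compounds**

F1 | step 11 | (S)-2-methyl-2-[(R)-4-methyl-2-methylidene-10-phenyldecyl]oxetane | C[C@]1(CC(=C)C[C@H](C)CCCCCCc2ccccc2)CCO1
F2 | step 11 | (3R,7R)-3-hydroperoxy-3,7-dimethyl-5-methylidene-13-phenyltridecan-1-ol | OCC[C@](C)(OO)CC(=C)C[C@H](C)CCCCCCc1ccccc1
F3 | step 11 | acetoxy{[(5S)-5-(2-hydroxyethyl)-5-methyl-3-[(2R)-2-methyl-8-phenyloctyl]-1,2-dioxolan-3-yl]methyl}mercury, both C3 epimers | OCC[C@@]1(C)CC(C[Hg]OC(C)=O)(C[C@H](C)CCCCCCc2ccccc2)OO1
F4 | step 9 | (S)-3-hydroperoxy-5-hydroxy-N-methoxy-N,3-dimethylpentanamide | CON(C)C(=O)C[C@@](C)(OO)CCO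
F5 | step 9 | N-methoxy-N-methyl-2-[(S)-3,3,7-trimethyl-1,2,4-trioxepan-7-yl]acetamide | CON(C)C(=O)C[C@]1(C)CCOC(C)(C)OO1
F6 | step 9 | (R)-4-methyl-10-phenyl-1-[(S)-3,3,7-trimethyl-1,2,4-trioxepan-7-yl]decan-2-one | O=C(C[C@H](C)CCCCCCc1ccccc1)C[C@]1(C)CCOC(C)(C)OO1
F7 | step 8 | 2-[(2R)-2-methyloxetan-2-yl]acetaldehyde | O=CC[C@@]1(C)CCO1
F8 | step 8 | (4R)-4-methyl-1-[(2R)-2-methyloxetan-2-yl]-10-phenyldecan-2-ol, both C2 epimers | C[C@]1(CC(O)C[C@H](C)CCCCCCc2ccccc2)CCO1
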